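**Retrosynthetic overview**
- The target is a (2S,3R,4R)-2-aryl-3-(hydroxymethyl)-4-benzyl-oxolane; the last operation is O-debenzylation of the phenol.
- The oxolane (second and final ring) is closed by acid-mediated C2–O bond formation from an open (2R,3R)-triol, with C2 set under ring control (aryl trans to CH2OH).
- The triol comes from LiAlH4 reduction of a trans-3-benzyl-4-aroyl-γ-butyrolactone (first, temporary ring), built by hydroxymethylation with formaldehyde and lactonisation of a γ-keto ester; the trans lactone relays C3 to C4.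
- Key disconnection: the ArC(=O)–CH2 bond of the γ-keto ester, made from a carbene-generated acyl anion equivalent of veratraldehyde and a 2-(arylmethyl)acrylate (asymmetric Stetter; enantioselective protonation sets the one seeded stereocentre).
- The acrylate comes from an arylboronic acid and methyl 2-(bromomethyl)acrylate.

The enantiomer of the triazolium precatalyst that gives the (R)-configured γ-keto ester is used in step 2.

**Step 1**
Reactants: 1 [4-(benzyloxy)-3-methoxyphenyl]boronic acid; 2 methyl 2-(bromomethyl)prop-2-enoate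
Product: 3 methyl 2-{[4-(benzyloxy)-3-methoxyphenyl]methyl}prop-2-enoate
Conditions: Pd(PPh3)4 (3 mol%), K2CO3, THF/H2O, 60 °C
Reagents that add atoms: none
Why: Suzuki–Miyaura allyl–aryl cross-coupling, in which oxidative addition to the allylic bromide gives a symmetrical 2-(methoxycarbonyl)allyl-palladium species so that only the 2-benzylacrylate can form; no stereocentre is created.

**Step 2**
Reactants: 3 methyl 2-{[4-(benzyloxy)-3-methoxyphenyl]methyl}prop-2-enoate; 4 3,4-dimethoxybenzaldehyde (1.5 equiv)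
Product: 6 methyl (2R)-2-{[4-(benzyloxy)-3-methoxyphenyl]methyl}-4-(3,4-dimethoxyphenyl)-4-oxobutanoate, via Breslow intermediate 5 (not isolated)
Conditions: 5-benzyl-2-mesityl-6,8-dihydro-5H-[1,2,4]triazolo[3,4-c][1,4]oxazin-2-ium BF4 (10 mol%) of the handedness that delivers (R)-6, KOtBu (10 mol%), toluene, 0 °C to rt
Reagents that add atoms: none
Why: Asymmetric intermolecular Stetter reaction, in which the carbene turns the normally electrophilic aldehyde carbon of 4 into an acyl anion equivalent (5) that adds to the electrophilic CH2 terminus of acrylate 3, and the resulting ester enolate is protonated face-selectively inside the chiral carbene-bound adduct before catalyst release, setting C2 as R (known reaction class: carbene-catalysed Stetter addition to α-substituted acrylates with enantio-determining protonation).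

**Step 3**
Reactants: 6 methyl (2R)-2-{[4-(benzyloxy)-3-methoxyphenyl]methyl}-4-(3,4-dimethoxyphenyl)-4-oxobutanoate; 7 formaldehyde (37% aqueous, 1.2 equiv)
Product: 11 (3R,4R)-3-{[4-(benzyloxy)-3-methoxyphenyl]methyl}-4-(3,4-dimethoxybenzoyl)oxolan-2-one, via sodium keto-carboxylate 8 (not isolated), via sodium hydroxymethyl keto-carboxylate 9 (not isolated), via lactone C4-epimer mixture 10 (not isolated)
Conditions: NaOH (2.2 equiv), THF/MeOH/H2O, rt; aq. HCHO, 0 °C to rt; 2 M HCl to pH 1, rt; then DBU (0.2 equiv), CH2Cl2, rt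
Reagents that add atoms: sodium hydroxide, [Na+].[OH-] (its oxygen enters the carboxylate that closes the lactone)
Why: Saponification followed by crossed-aldol hydroxymethylation at the ketone α-CH2 (the carboxylate blocks deprotonation at the C2 stereocentre, and any dehydrated enone converges by 5-exo oxa-Michael closure), then acid lactonisation and DBU epimerisation of the ketone α-centre to the thermodynamically favoured trans lactone, so that C4 (R) is relayed from C3 (R).

**Step 4**
Reactants: 11 (3R,4R)-3-{[4-(benzyloxy)-3-methoxyphenyl]methyl}-4-(3,4-dimethoxybenzoyl)oxolan-2-one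
Product: 12 (2R,3R)-2-{[4-(benzyloxy)-3-methoxyphenyl]methyl}-3-[(3,4-dimethoxyphenyl)(hydroxy)methyl]butane-1,4-diol (both carbinol epimers)
Conditions: LiAlH4 (2.5 equiv), THF, 0 °C to rt; Na2SO4·10H2O quench
Reagents that add atoms: none
Why: Hydride reduction of the lactone to the 1,4-diol and of the ketone to the benzylic alcohol is faster than enolisation, so C2 and C3 are retained, and the unselectively formed carbinol centre is inconsequential because it is ionised in step 5.

**Step 5**
Reactants: 12 (2R,3R)-2-{[4-(benzyloxy)-3-methoxyphenyl]methyl}-3-[(3,4-dimethoxyphenyl)(hydroxy)methyl]butane-1,4-diol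
Product: 13 [(2S,3R,4R)-4-{[4-(benzyloxy)-3-methoxyphenyl]methyl}-2-(3,4-dimethoxyphenyl)oxolan-3-yl]methanol
Conditions: CSA (10 mol%), CH2Cl2, 0 °C to rt
Reagents that add atoms: none
Why: Acid-catalysed SN1 cycloetherification, in which the electron-rich benzylic alcohol ionises and is captured 5-exo by the C1 hydroxyl (the other primary hydroxyl could only give an oxetane), and reversible closure places the aryl group trans to the adjacent CH2OH, setting C2 as S, while mild acid and low temperature suppress Friedel–Crafts closure to an aryltetralin.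

**Step 6**
Reactants: 13 [(2S,3R,4R)-4-{[4-(benzyloxy)-3-methoxyphenyl]methyl}-2-(3,4-dimethoxyphenyl)oxolan-3-yl]methanol
Product: 14 4-{[(3R,4R,5S)-5-(3,4-dimethoxyphenyl)-4-(hydroxymethyl)oxolan-3-yl]methyl}-2-methoxyphenol
Conditions: H2 (1 atm), 10% Pd/C, EtOAc, rt, stopped at full conversion
Reagents that add atoms: none
Why: Catalytic hydrogenolysis of the aryl benzyl ether is much faster than cleavage of the ring benzylic C–O bond under neutral conditions at 1 atm, so the three stereocentres and the oxolane are untouched.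

**Compound list**
1 | [4-(benzyloxy)-3-methoxyphenyl]boronic acid | OB(O)c1ccc(OCc2ccccc2)c(OC)c1 | starting material
2 | methyl 2-(bromomethyl)prop-2-enoate | COC(=O)C(=C)CBr | starting material
3 | methyl 2-{[4-(benzyloxy)-3-methoxyphenyl]methyl}prop-2-enoate | COC(=O)C(=C)Cc1ccc(OCc2ccccc2)c(OC)c1 | intermediate
4 | 3,4-dimethoxybenzaldehyde (veratraldehyde) | COc1ccc(C=O)cc1OC | starting material
5 | Breslow intermediate: {5-benzyl-2-mesityl-5,6-dihydro-8H-[1,2,4]triazolo[3,4-c][1,4]oxazin-3(2H)-ylidene}(3,4-dimethoxyphenyl)methanol (enaminol of 4 and the carbene, C=C geometry not defined, hand of the carbene not drawn) | OC(c1ccc(OC)c(OC)c1)=C1N(c2c(C)cc(C)cc2C)N=C2COCC(Cc3ccccc3)N12 | intermediate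
6 | methyl (2R)-2-{[4-(benzyloxy)-3-methoxyphenyl]methyl}-4-(3,4-dimethoxyphenyl)-4-oxobutanoate | COC(=O)[C@H](Cc1ccc(OCc2ccccc2)c(OC)c1)CC(=O)c1ccc(OC)c(OC)c1 | intermediate
7 | formaldehyde (37% aqueous solution) | C=O | starting material
8 | sodium (2R)-2-{[4-(benzyloxy)-3-methoxyphenyl]methyl}-4-(3,4-dimethoxyphenyl)-4-oxobutanoate | [Na+].[O-]C(=O)[C@H](Cc1ccc(OCc2ccccc2)c(OC)c1)CC(=O)c1ccc(OC)c(OC)c1 | intermediate
9 | sodium (2R)-2-{[4-(benzyloxy)-3-methoxyphenyl]methyl}-4-(3,4-dimethoxyphenyl)-3-(hydroxymethyl)-4-oxobutanoate (both C3 epimers) | [Na+].[O-]C(=O)[C@H](Cc1ccc(OCc2ccccc2)c(OC)c1)C(CO)C(=O)c1ccc(OC)c(OC)c1 | intermediate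
10 | (3R)-3-{[4-(benzyloxy)-3-methoxyphenyl]methyl}-4-(3,4-dimethoxybenzoyl)oxolan-2-one (cis/trans mixture at C4) | O=C1OCC(C(=O)c2ccc(OC)c(OC)c2)[C@H]1Cc1ccc(OCc2ccccc2)c(OC)c1 | intermediate
11 | (3R,4R)-3-{[4-(benzyloxy)-3-methoxyphenyl]methyl}-4-(3,4-dimethoxybenzoyl)oxolan-2-one (trans) | O=C1OC[C@H](C(=O)c2ccc(OC)c(OC)c2)[C@H]1Cc1ccc(OCc2ccccc2)c(OC)c1 | intermediate
12 | (2R,3R)-2-{[4-(benzyloxy)-3-methoxyphenyl]methyl}-3-[(3,4-dimethoxyphenyl)(hydroxy)methyl]butane-1,4-diol (both carbinol epimers) | OC[C@H](Cc1ccc(OCc2ccccc2)c(OC)c1)[C@H](CO)C(O)c1ccc(OC)c(OC)c1 | intermediate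
13 | [(2S,3R,4R)-4-{[4-(benzyloxy)-3-methoxyphenyl]methyl}-2-(3,4-dimethoxyphenyl)oxolan-3-yl]methanol | COc1cc(C[C@H]2CO[C@H](c3ccc(OC)c(OC)c3)[C@H]2CO)ccc1OCc1ccccc1 | intermediate
14 | 4-{[(3R,4R,5S)-5-(3,4-dimethoxyphenyl)-4-(hydroxymethyl)oxolan-3-yl]methyl}-2-methoxyphenol | COc1cc(C[C@H]2CO[C@H](c3ccc(OC)c(OC)c3)[C@H]2CO)ccc1O | target

**Totals**
Total step count: 6. Longest linear sequence: 6 steps (1 or 2 to 14).

**Steps most likely to fail, with fallbacks**

Step 2 (Stetter): the electron-rich aldehyde may turn over slowly or stall at the benzoin stage, or the protonation may give low ee. The fallback sets out from 1 and replaces catalytic protonation control by auxiliary-controlled enolate alkylation with an α-bromo ketone. Rh-catalysed 1,4-addition of 1 to (S)-3-acryloyl-4-benzyl-1,3-oxazolidin-2-one ([Rh(cod)OH]2, dioxane/H2O) gives the imide (4S)-4-benzyl-3-{3-[4-(benzyloxy)-3-methoxyphenyl]propanoyl}-1,3-oxazolidin-2-one F1. Its sodium enolate (NaHMDS, THF, −78 °C) is alkylated by 2-bromo-1-(3,4-dimethoxyphenyl)ethan-1-one on the face away from the auxiliary benzyl group to give (4S)-4-benzyl-3-[(2R)-2-{[4-(benzyloxy)-3-methoxyphenyl]methyl}-4-(3,4-dimethoxyphenyl)-4-oxobutanoyl]-1,3-oxazolidin-2-one F2. LiOH/H2O2 removes the auxiliary to give (2R)-2-{[4-(benzyloxy)-3-methoxyphenyl]methyl}-4-(3,4-dimethoxyphenyl)-4-oxobutanoic acid F3, which with NaOH is compound 8, where the route is rejoined inside step 3.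

Step 3 (hydroxymethylation/lactonisation): double hydroxymethylation or base-induced dehydration may erode the yield. The fallback sets out from 6 and makes the aldol a single, Lewis-acid-mediated event on a preformed enol ether. TMSOTf/Et3N (CH2Cl2, 0 °C) converts the ketone into methyl (2R,3Z)-2-{[4-(benzyloxy)-3-methoxyphenyl]methyl}-4-(3,4-dimethoxyphenyl)-4-[(trimethylsilyl)oxy]but-3-enoate F4. Mukaiyama aldol reaction with aqueous formaldehyde and catalytic Yb(OTf)3 in THF/H2O gives methyl (2R)-2-{[4-(benzyloxy)-3-methoxyphenyl]methyl}-4-(3,4-dimethoxyphenyl)-3-(hydroxymethyl)-4-oxobutanoate F5 as a C3-epimer mixture. Catalytic TsOH in toluene at 60 °C lactonises F5 with loss of methanol to compound 10, where the route is rejoined for the DBU equilibration to 11.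

Step 6 (hydrogenolysis): the 2-aryl-oxolane C–O bond may also be cleaved, opening the ring. The fallback sets out from 12 and removes the benzyl group before the ring exists. Hydrogenolysis of 12 (H2, Pd/C, EtOAc) gives (2R,3R)-2-[(3,4-dimethoxyphenyl)(hydroxy)methyl]-3-[(4-hydroxy-3-methoxyphenyl)methyl]butane-1,4-diol F6. CSA-catalysed cyclisation of F6 (CH2Cl2/THF, 0 °C to rt), as in step 5, then gives compound 14 directly.

**Further compounds**
F1 | step 2 | (4S)-4-benzyl-3-{3-[4-(benzyloxy)-3-methoxyphenyl]propanoyl}-1,3-oxazolidin-2-one | O=C(CCc1ccc(OCc2ccccc2)c(OC)c1)N1[C@@H](Cc2ccccc2)COC1=O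
F2 | step 2 | (4S)-4-benzyl-3-[(2R)-2-{[4-(benzyloxy)-3-methoxyphenyl]methyl}-4-(3,4-dimethoxyphenyl)-4-oxobutanoyl]-1,3-oxazolidin-2-one | O=C([C@H](Cc1ccc(OCc2ccccc2)c(OC)c1)CC(=O)c1ccc(OC)c(OC)c1)N1[C@@H](Cc2ccccc2)COC1=O
F3 | step 2 | (2R)-2-{[4-(benzyloxy)-3-methoxyphenyl]methyl}-4-(3,4-dimethoxyphenyl)-4-oxobutanoic acid | OC(=O)[C@H](Cc1ccc(OCc2ccccc2)c(OC)c1)CC(=O)c1ccc(OC)c(OC)c1
F4 | step 3 | methyl (2R,3Z)-2-{[4-(benzyloxy)-3-methoxyphenyl]methyl}-4-(3,4-dimethoxyphenyl)-4-[(trimethylsilyl)oxy]but-3-enoate | COC(=O)[C@H](Cc1ccc(OCc2ccccc2)c(OC)c1)/C=C(\O[Si](C)(C)C)c1ccc(OC)c(OC)c1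
F5 | step 3 | methyl (2R)-2-{[4-(benzyloxy)-3-methoxyphenyl]methyl}-4-(3,4-dimethoxyphenyl)-3-(hydroxymethyl)-4-oxobutanoate (both C3 epimers) | COC(=O)[C@H](Cc1ccc(OCc2ccccc2)c(OC)c1)C(CO)C(=O)c1ccc(OC)c(OC)c1
F6 | step 6 | (2R,3R)-2-[(3,4-dimethoxyphenyl)(hydroxy)methyl]-3-[(4-hydroxy-3-methoxyphenyl)methyl]butane-1,4-diol (both carbinol epimers) | OC[C@H](Cc1ccc(O)c(OC)c1)[C@H](CO)C(O)c1ccc(OC)c(OC)c1
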